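Atom numbers follow the target SMILES: C1 (exo-methylene), C2, C3 (lactone C=O), O4, C5(Me), C6, C7, C8, C9, C10(OH), C11(Me)(OH), C12, C13, C14=C15(Me), C16, C17, C18(OH). Retrosynthetic cuts, in order: C1=C2, then C10–C11, then O4–C5, then C6–C7.
Feature used: the secondary/tertiary diol C10(OH)–C11(Me)(OH) lies inside the 14-membered carbocycle C5–C18 and is the reduced form of a C10 aldehyde plus a C11 methyl ketone, so this bond can be made last by reductive carbonyl coupling.
Forward: fragment A (C5, C6, C11–C18, from nerylacetone) and fragment B (C2, C3, C7–C10, from an Evans alkylation) are joined at C6=C7 by Julia–Kocienski olefination and the alkene is saturated. The ε-lactone (O4, C3, C2, C8, C7, C6, C5) is closed next by epoxide opening, then the 14-membered ring by SmI2 pinacol coupling, and the exo-methylene is added last.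
Stereochemistry: C5 and C18 come from a Katsuki–Sharpless epoxidation (C5 is inverted in the lactonization), C8 from the oxazolidinone-controlled alkylation, C10 and C11 from the samarium-bridged ring closure, and Z-C14=C15 from nerylacetone.

Key step: step 16

Assumption: commercial nerylacetone is taken as the geometrically pure (Z)-isomer, whose alkene becomes C14=C15 unchanged.

Step 1
Reactants: 1 nerylacetone, (5Z)-6,10-dimethylundeca-5,9-dien-2-one
Product: 2 nerylacetone ethylene ketal, 2-[(3Z)-4,8-dimethylnona-3,7-dien-1-yl]-2-methyl-1,3-dioxolane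
Conditions: HOCH2CH2OH, PPTS (cat.), benzene, reflux (Dean–Stark)
Reagents that add atoms: ethylene glycol, OCCO
Why: Acid-catalysed ketalization with azeotropic removal of water masks the future C11 ketone under conditions too mild to isomerize the trisubstituted alkenes.

Step 2
Reactants: 2 nerylacetone ethylene ketal
Product: 3 (2E,6Z)-2,6-dimethyl-9-(2-methyl-1,3-dioxolan-2-yl)nona-2,6-dien-1-ol
Conditions: SeO2 (cat.), tBuOOH (70% aq.), salicylic acid (cat.), CH2Cl2, 25 °C, stopped at partial conversion
Reagents that add atoms: tert-butyl hydroperoxide, CC(C)(C)OO (the oxygen atom, relayed through catalytic selenium dioxide, O=[Se]=O)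
Why: Riley allylic oxidation (ene reaction, then [2,3]-sigmatropic shift) attacks the more reactive terminal isopropylidene unit at its (E)-methyl group, giving the (E)-allylic alcohol whose CH2OH carbon is C6.

Step 3
Reactants: 3 (2E,6Z)-allylic alcohol
Product: 4 {(2S,3S)-2-methyl-3-[(3Z)-3-methyl-6-(2-methyl-1,3-dioxolan-2-yl)hex-3-en-1-yl]oxiran-2-yl}methanol
Conditions: Ti(OiPr)4 (cat.), L-(+)-diethyl tartrate (cat.), tBuOOH (anhydrous, in decane), 4 Å MS, CH2Cl2, −20 °C
Reagents that add atoms: tert-butyl hydroperoxide, CC(C)(C)OO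
Why: Katsuki–Sharpless asymmetric epoxidation is directed by the allylic hydroxyl, the L-(+)-tartrate catalyst delivering oxygen to the face that gives the (2S,3S)-epoxide (C5 S, C18 S), while the remote Z-alkene has no allylic hydroxyl and should not react.

Step 4
Reactants: 4 (2S,3S)-epoxy alcohol
Product: 5 (2R,3S)-2-methyl-3-[(3Z)-3-methyl-6-(2-methyl-1,3-dioxolan-2-yl)hex-3-en-1-yl]oxirane-2-carbaldehyde (same spatial arrangement as 4; the descriptor at C5 changes by priority only)
Conditions: Dess–Martin periodinane, pyridine, CH2Cl2, 0 °C → rt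
Reagents that add atoms: none
Why: Dess–Martin oxidation under pyridine buffering stops at the aldehyde, and because the α-carbon C5 is quaternary the epoxy aldehyde can neither enolize nor epimerize.

Step 5
Reactants: 6 (S)-4-benzyloxazolidin-2-one; 7 pent-4-enoyl chloride
Product: 9 (S)-4-benzyl-3-(pent-4-enoyl)oxazolidin-2-one, via lithium oxazolidinide 8 (not isolated)
Conditions: n-BuLi, THF, −78 °C; then 7, −78 → 0 °C
Reagents that add atoms: none
Why: N-Acylation of the lithiated Evans oxazolidinone with the acid chloride is a standard, clean imide synthesis.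

Step 6
Reactants: 9 (S)-4-benzyl-3-(pent-4-enoyl)oxazolidin-2-one
Product: 11 tert-butyl (R)-3-[(S)-4-benzyl-2-oxooxazolidine-3-carbonyl]hex-5-enoate, via sodium enolate 10 (not isolated)
Conditions: NaN(SiMe3)2, THF, −78 °C; BrCH2CO2tBu, −78 → −40 °C
Reagents that add atoms: tert-butyl bromoacetate, CC(C)(C)OC(=O)CBr
Why: Evans asymmetric alkylation, in which the chelated sodium (Z)-enolate is alkylated on the face opposite the benzyl group, sets C8 as R.

Step 7
Reactants: 11 alkylated imide
Product: 13 tert-butyl (R)-3-[(S)-4-benzyl-2-oxooxazolidine-3-carbonyl]-4-(1,3-dioxolan-2-yl)butanoate, via aldehyde 12 (not isolated)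
Conditions: O3, CH2Cl2, −78 °C; Me2S, −78 °C → rt; then HOCH2CH2OH, PPTS (cat.), benzene, reflux (Dean–Stark)
Reagents that add atoms: ozone, [O-][O+]=O (oxygen of the non-isolated aldehyde 12 only); ethylene glycol, OCCO
Why: Ozonolysis cleaves the only alkene to the C10 aldehyde, which is acetalized at once (acid-catalysed dioxolane formation) so that it survives the later hydride, carbanion and diimide steps, the tert-butyl ester and imide being inert to PPTS.

Step 8
Reactants: 13 dioxolane imide
Product: 14 tert-butyl (R)-4-(1,3-dioxolan-2-yl)-3-(hydroxymethyl)butanoate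
Conditions: LiBH4, MeOH (1 equiv), THF, 0 °C
Reagents that add atoms: none
Why: Reductive removal of the Evans auxiliary with LiBH4 reduces only the activated imide carbonyl to the C7 primary alcohol, and the hindered tert-butyl ester resists both reduction and γ-lactonization.

Step 9
Reactants: 14 hydroxy ester
Product: 15 tert-butyl (R)-4-(1,3-dioxolan-2-yl)-3-{[(1-phenyl-1H-tetrazol-5-yl)sulfanyl]methyl}butanoate
Conditions: 1-phenyl-1H-tetrazole-5-thiol, PPh3, DIAD, THF, 0 °C → rt
Reagents that add atoms: 1-phenyl-1H-tetrazole-5-thiol, Sc1nnnn1-c1ccccc1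
Why: Mitsunobu thioetherification of the primary alcohol with the acidic tetrazolethiol is an SN2 reaction at C7 that touches no stereocentre.

Step 10
Reactants: 15 sulfide
Product: 16 tert-butyl (R)-4-(1,3-dioxolan-2-yl)-3-{[(1-phenyl-1H-tetrazol-5-yl)sulfonyl]methyl}butanoate
Conditions: (NH4)6Mo7O24·4H2O (cat.), 30% aq. H2O2, EtOH, 0 °C → rt
Reagents that add atoms: hydrogen peroxide, OO
Why: Molybdate-catalysed peroxide oxidation of the sulfide to the sulfone is reliable here because this fragment has no alkene or other oxidizable group.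

Step 11
Reactants: 16 sulfone; 5 epoxy aldehyde
Product: 18 tert-butyl (3R,4E)-3-(1,3-dioxolan-2-ylmethyl)-5-{(2S,3S)-2-methyl-3-[(3Z)-3-methyl-6-(2-methyl-1,3-dioxolan-2-yl)hex-3-en-1-yl]oxiran-2-yl}pent-4-enoate (E expected to predominate; either geometry is usable), via metalated sulfone 17 (not isolated)
Conditions: KN(SiMe3)2 added to 16 + 5, DME, −60 °C → rt
Reagents that add atoms: none
Why: Julia–Kocienski olefination (addition of the metalated sulfone to the non-enolizable aldehyde, Smiles rearrangement, loss of SO2 and tetrazololate) joins the fragments at C6=C7, and adding the base to the mixture of partners limits self-condensation of the sulfone.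

Step 12
Reactants: 18 vinyl epoxide
Product: 19 tert-butyl (3R)-3-(1,3-dioxolan-2-ylmethyl)-5-{(2S,3S)-2-methyl-3-[(3Z)-3-methyl-6-(2-methyl-1,3-dioxolan-2-yl)hex-3-en-1-yl]oxiran-2-yl}pentanoate
Conditions: 2-nitrobenzenesulfonyl hydrazide, Et3N, CH2Cl2, rt
Reagents that add atoms: none
Why: Diimide reduction (concerted syn transfer of two hydrogens) should saturate the 1,2-disubstituted C6=C7 alkene much faster than the trisubstituted C14=C15 alkene and leaves the allylic epoxide intact, which metal-catalysed hydrogenation would not.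

Step 13
Reactants: 19 epoxy tert-butyl ester
Product: 20 (4R,7R)-4-(1,3-dioxolan-2-ylmethyl)-7-[(1S,4Z)-1-hydroxy-4-methyl-7-(2-methyl-1,3-dioxolan-2-yl)hept-4-en-1-yl]-7-methyloxepan-2-one (C5 R, C8 R, C18 S)
Conditions: CSA (0.2 equiv), CH2Cl2 (0.01 M), 0 °C → rt
Reagents that add atoms: none
Why: Acid-catalysed epoxide-opening lactonization, in which the ester carbonyl oxygen attacks the activated epoxide at its tertiary carbon C5 in a 7-exo mode with inversion (C5 becomes R, C18 keeps its oxygen as S) and the dialkoxycarbenium ion loses isobutene, as known for epoxy tert-butyl esters and carbonates.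

Step 14
Reactants: 20 hydroxy lactone
Product: 21 C18 tert-butyldimethylsilyl ether of 20
Conditions: TBSOTf, 2,6-lutidine, CH2Cl2, −78 °C
Reagents that add atoms: tert-butyldimethylsilyl triflate, CC(C)(C)[Si](C)(C)OS(=O)(=O)C(F)(F)F
Why: Silyl triflate silylation of the hindered secondary C18 hydroxyl is fast at −78 °C, where the two dioxolanes are not attacked.

Step 15
Reactants: 21 silyl ether bis-dioxolane
Product: 22 2-[(4R,7R)-7-{(1S,4Z)-1-[(tert-butyldimethylsilyl)oxy]-4-methyl-8-oxonon-4-en-1-yl}-7-methyl-2-oxooxepan-4-yl]acetaldehyde (ε-lactone keto-aldehyde)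
Conditions: PPTS, acetone–H2O (9:1), reflux
Reagents that add atoms: water, O
Why: Acid-catalysed acetal hydrolysis/transacetalization in wet acetone unmasks the C10 aldehyde and the C11 ketone together, while the hindered secondary TBS ether and the lactone tolerate PPTS.

Step 16
Reactants: 22 ε-lactone keto-aldehyde
Product: 23 14-membered (10R,11S)-diol lactone with C18 as its TBS ether (the target skeleton without C1; 5R,8R,18S; 14Z)
Conditions: SmI2 (0.1 M in THF, 5 equiv), THF, 25 °C, 22 added by syringe pump over 12 h (final 2 mM), no HMPA; aq. NaHCO3 work-up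
Reagents that add atoms: none
Why: Divalent samarium transfers one electron to the aldehyde, the more easily reduced carbonyl, and the samarium-bound C10 ketyl adds to the C11 ketone carbon held on the same trivalent samarium centre, after which a second electron transfer and protonation at work-up give the diol; this is an intramolecular SmI2 pinacol coupling, the closest known reaction type being keto–aldehyde pinacol macrocyclization to 14-membered cembranoid diols with SmI2 or low-valent titanium. The 14-membered ring C5–C18 closes end to end in a 14-exo-trig radical addition to the ketone C=O, helped by high dilution and by two turn elements already in the chain, the Z-C14=C15 alkene and the ε-lactone that ties C5 to C8. C10 and C11 are formed in the same event: their relative cis-diol configuration (10R,11S) is controlled by the samarium bridge, which holds both oxygens syn in a five-membered chelate while the ring carbons C9 and C12 leave it on the same side. Their configuration relative to C8 is controlled by the existing centres through the lactone-bridged conformation (C8 arm pseudo-equatorial, ketone approached on the face away from the C5 methyl and the silyloxy arm); this facial selectivity is what the step needs and is its least secure point, so minor diastereomers would be removed by chromatography. Chemoselectivity is secured by the substrate, since the lactone, the silyl ether and the unactivated trisubstituted alkene are inert to SmI2 in THF and the ketyl-trapping exo-methylene is not yet present.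

Step 17
Reactants: 23 macrocyclic diol
Product: 24 10,11-bis(triethylsilyl) ether of 23
Conditions: TESOTf (3 equiv), 2,6-lutidine, CH2Cl2, −78 → 0 °C
Reagents that add atoms: triethylsilyl triflate, CC[Si](CC)(CC)OS(=O)(=O)C(F)(F)F
Why: Silyl triflate silylation covers the secondary C10 and tertiary C11 hydroxyls, leaving the lactone α-protons as the only acidic site for the next step.

Step 18
Reactants: 24 tris-silyl ether lactone
Product: 26 2-(dimethylaminomethyl) lactone (C2 epimers), via lithium enolate 25 (not isolated)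
Conditions: LiN(iPr)2, THF, −78 °C; CH2=NMe2+ I− (Eschenmoser's salt), −78 °C → rt
Reagents that add atoms: Eschenmoser's salt (dimethylmethylideneammonium iodide), C=[N+](C)C.[I-]
Why: Mannich reaction of the lactone lithium enolate with Eschenmoser's salt places the aminomethyl carbon C1 on C2, whose configuration is irrelevant because it becomes sp2.

Step 19
Reactants: 26 Mannich base
Product: 28 α-methylene lactone tris-silyl ether (10,11-bis-TES and 18-TBS ether of the target), via ammonium iodide 27 (not isolated)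
Conditions: MeI (excess), CH2Cl2, rt; then DBU, rt
Reagents that add atoms: iodomethane, CI (methyl group of the non-isolated ammonium salt 27 only)
Why: Exhaustive N-methylation followed by base-induced β-elimination of trimethylamine (Hofmann-type E1cB) is the standard way to turn the Mannich base into the α-methylene lactone.

Step 20
Reactants: 28 α-methylene lactone tris-silyl ether
Product: 29 CNP0263298.1 (target; 5R,8R,10R,11S,18S; 14Z)
Conditions: HF·pyridine (excess), pyridine, THF, 0 °C → rt
Reagents that add atoms: none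
Why: Buffered fluoride desilylation removes the two triethylsilyl ethers and the hindered TBS ether without conjugate addition to the methylene lactone or ionization of the tertiary alcohol.

Compound list
1 | nerylacetone, (5Z)-6,10-dimethylundeca-5,9-dien-2-one | CC(C)=CCC/C(C)=C\CCC(C)=O | starting material
2 | 2-[(3Z)-4,8-dimethylnona-3,7-dien-1-yl]-2-methyl-1,3-dioxolane | CC(C)=CCC/C(C)=C\CCC1(C)OCCO1 | intermediate
3 | (2E,6Z)-2,6-dimethyl-9-(2-methyl-1,3-dioxolan-2-yl)nona-2,6-dien-1-ol | OC/C(C)=C/CC/C(C)=C\CCC1(C)OCCO1 | intermediate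
4 | {(2S,3S)-2-methyl-3-[(3Z)-3-methyl-6-(2-methyl-1,3-dioxolan-2-yl)hex-3-en-1-yl]oxiran-2-yl}methanol | OC[C@]1(C)O[C@H]1CC/C(C)=C\CCC2(C)OCCO2 | intermediate
5 | (2R,3S)-2-methyl-3-[(3Z)-3-methyl-6-(2-methyl-1,3-dioxolan-2-yl)hex-3-en-1-yl]oxirane-2-carbaldehyde | O=C[C@]1(C)O[C@H]1CC/C(C)=C\CCC2(C)OCCO2 | intermediate
6 | (S)-4-benzyloxazolidin-2-one | O=C1OC[C@H](Cc2ccccc2)N1 | starting material
7 | pent-4-enoyl chloride | C=CCCC(=O)Cl | starting material
8 | lithium (S)-4-benzyl-2-oxooxazolidin-3-ide (not isolated) | [Li+].O=C1OC[C@H](Cc2ccccc2)[N-]1 | intermediate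
9 | (S)-4-benzyl-3-(pent-4-enoyl)oxazolidin-2-one | C=CCCC(=O)N1[C@@H](Cc2ccccc2)COC1=O | intermediate
10 | sodium (Z)-enolate of 9 (not isolated) | [Na+].[O-]/C(=C\CC=C)N1[C@@H](Cc2ccccc2)COC1=O | intermediate
11 | tert-butyl (R)-3-[(S)-4-benzyl-2-oxooxazolidine-3-carbonyl]hex-5-enoate | CC(C)(C)OC(=O)C[C@@H](CC=C)C(=O)N1[C@@H](Cc2ccccc2)COC1=O | intermediate
12 | tert-butyl (R)-3-[(S)-4-benzyl-2-oxooxazolidine-3-carbonyl]-5-oxopentanoate (not isolated) | CC(C)(C)OC(=O)C[C@@H](CC=O)C(=O)N1[C@@H](Cc2ccccc2)COC1=O | intermediate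
13 | tert-butyl (R)-3-[(S)-4-benzyl-2-oxooxazolidine-3-carbonyl]-4-(1,3-dioxolan-2-yl)butanoate | CC(C)(C)OC(=O)C[C@@H](CC1OCCO1)C(=O)N2[C@@H](Cc3ccccc3)COC2=O | intermediate
14 | tert-butyl (R)-4-(1,3-dioxolan-2-yl)-3-(hydroxymethyl)butanoate | CC(C)(C)OC(=O)C[C@@H](CC1OCCO1)CO | intermediate
15 | tert-butyl (R)-4-(1,3-dioxolan-2-yl)-3-{[(1-phenyl-1H-tetrazol-5-yl)sulfanyl]methyl}butanoate | CC(C)(C)OC(=O)C[C@@H](CC1OCCO1)CSc2nnnn2-c3ccccc3 | intermediate
16 | tert-butyl (R)-4-(1,3-dioxolan-2-yl)-3-{[(1-phenyl-1H-tetrazol-5-yl)sulfonyl]methyl}butanoate | CC(C)(C)OC(=O)C[C@@H](CC1OCCO1)CS(=O)(=O)c2nnnn2-c3ccccc3 | intermediate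
17 | potassium α-sulfonyl carbanion of 16 (not isolated) | [K+].CC(C)(C)OC(=O)C[C@@H](CC1OCCO1)[CH-]S(=O)(=O)c2nnnn2-c3ccccc3 | intermediate
18 | tert-butyl (3R,4E)-3-(1,3-dioxolan-2-ylmethyl)-5-{(2S,3S)-2-methyl-3-[(3Z)-3-methyl-6-(2-methyl-1,3-dioxolan-2-yl)hex-3-en-1-yl]oxiran-2-yl}pent-4-enoate | CC(C)(C)OC(=O)C[C@@H](CC1OCCO1)/C=C/[C@]2(C)O[C@H]2CC/C(C)=C\CCC3(C)OCCO3 | intermediate
19 | tert-butyl (3R)-3-(1,3-dioxolan-2-ylmethyl)-5-{(2S,3S)-2-methyl-3-[(3Z)-3-methyl-6-(2-methyl-1,3-dioxolan-2-yl)hex-3-en-1-yl]oxiran-2-yl}pentanoate | CC(C)(C)OC(=O)C[C@@H](CC1OCCO1)CC[C@]2(C)O[C@H]2CC/C(C)=C\CCC3(C)OCCO3 | intermediate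
20 | (4R,7R)-4-(1,3-dioxolan-2-ylmethyl)-7-[(1S,4Z)-1-hydroxy-4-methyl-7-(2-methyl-1,3-dioxolan-2-yl)hept-4-en-1-yl]-7-methyloxepan-2-one | C1(OCCO1)C[C@H]2CC[C@@](C)(OC(=O)C2)[C@@H](O)CC/C(C)=C\CCC3(C)OCCO3 | intermediate
21 | C18 tert-butyldimethylsilyl ether of 20 | C1(OCCO1)C[C@H]2CC[C@@](C)(OC(=O)C2)[C@@H](O[Si](C)(C)C(C)(C)C)CC/C(C)=C\CCC3(C)OCCO3 | intermediate
22 | 2-[(4R,7R)-7-{(1S,4Z)-1-[(tert-butyldimethylsilyl)oxy]-4-methyl-8-oxonon-4-en-1-yl}-7-methyl-2-oxooxepan-4-yl]acetaldehyde | O=CC[C@H]1CC[C@@](C)(OC(=O)C1)[C@@H](O[Si](C)(C)C(C)(C)C)CC/C(C)=C\CCC(C)=O | intermediate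
23 | 14-membered (10R,11S)-diol ε-lactone, C18 TBS ether, no exo-methylene (5R,8R,18S; 14Z) | C1C(=O)O[C@]2(C)CC[C@@H]1C[C@@H](O)[C@@](C)(O)CC/C=C(/C)CC[C@@H]2O[Si](C)(C)C(C)(C)C | intermediate
24 | 10,11-bis(triethylsilyl) ether of 23 | C1C(=O)O[C@]2(C)CC[C@@H]1C[C@@H](O[Si](CC)(CC)CC)[C@@](C)(O[Si](CC)(CC)CC)CC/C=C(/C)CC[C@@H]2O[Si](C)(C)C(C)(C)C | intermediate
25 | lithium enolate of 24 (C2=C3; not isolated) | [Li+].C1=C([O-])O[C@]2(C)CC[C@@H]1C[C@@H](O[Si](CC)(CC)CC)[C@@](C)(O[Si](CC)(CC)CC)CC/C=C(/C)CC[C@@H]2O[Si](C)(C)C(C)(C)C | intermediate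
26 | 2-(dimethylaminomethyl) derivative of 24 (C2 epimers) | CN(C)CC1C(=O)O[C@]2(C)CC[C@@H]1C[C@@H](O[Si](CC)(CC)CC)[C@@](C)(O[Si](CC)(CC)CC)CC/C=C(/C)CC[C@@H]2O[Si](C)(C)C(C)(C)C | intermediate
27 | trimethylammonium iodide from 26 (not isolated) | C[N+](C)(C)CC1C(=O)O[C@]2(C)CC[C@@H]1C[C@@H](O[Si](CC)(CC)CC)[C@@](C)(O[Si](CC)(CC)CC)CC/C=C(/C)CC[C@@H]2O[Si](C)(C)C(C)(C)C.[I-] | intermediate
28 | α-methylene lactone, 10,11-bis-TES and 18-TBS ether of the target | C=C1C(=O)O[C@]2(C)CC[C@@H]1C[C@@H](O[Si](CC)(CC)CC)[C@@](C)(O[Si](CC)(CC)CC)CC/C=C(/C)CC[C@@H]2O[Si](C)(C)C(C)(C)C | intermediate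
29 | CNP0263298.1 | C=C1C(=O)O[C@]2(C)CC[C@@H]1C[C@@H](O)[C@@](C)(O)CC/C=C(/C)CC[C@@H]2O | target

Total step count: 20. Longest linear sequence: 16 steps (steps 5–20, from 6 and 7); the nerylacetone branch (steps 1–4) joins at step 11.

Steps most likely to fail

Step 16 (pinacol macrocyclization). The end-to-end ketyl addition may be slower than reduction of the ketyl to the primary alcohol or than intermolecular coupling. The facial sense at C10 and C11 may also be poorly controlled, because a chelated transition state in a 14-membered ring can place C9 and C12 either cis or trans. Fallback: setting out from keto-aldehyde 22, the ring would be closed with low-valent titanium (TiCl3(DME)1.5, Zn–Cu couple, DME, 25 °C, slow addition) without relying on its C10 selectivity, giving 23 together with its (10S)-epimeric diol F1. Oxidation of the secondary C10 hydroxyl of the mixture (SO3·pyridine, DMSO, iPr2NEt) would converge both on the α-hydroxy ketone F2. Chelation-controlled reduction with Zn(BH4)2 (zinc bridging the C10 carbonyl and the C11 hydroxyl, hydride delivered from the outer, methyl-bearing face) would then return the cis-diol 23, where the route resumes. A wrong configuration at C11 is not corrected by this detour and would have to be separated.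

Step 13 (epoxide-opening lactonization). Hydride shift in the activated tertiary epoxide, or its capture by the C14=C15 alkene in a six-membered cation–olefin closure, may outrun the slower seven-membered attack of the ester oxygen. Fallback: setting out from epoxy ester 19, the C5–O bond would be made with water and the ring closed from the acyl side. Dilute aqueous HClO4 in THF opens trisubstituted epoxides at the tertiary carbon with inversion and hydrolyses both dioxolanes, giving the diol keto-aldehyde tert-butyl ester F3. Selective silylation of the secondary C18 hydroxyl (TBSOTf, 2,6-lutidine, −78 °C) gives the mono-TBS ether F4, and brief anhydrous CF3CO2H in CH2Cl2 at 0 °C frees the seco acid F5. Yamaguchi lactonization (2,4,6-trichlorobenzoyl chloride, Et3N, then DMAP, toluene, high dilution) onto the tertiary C5 hydroxyl then closes the seven-membered lactone and arrives at keto-aldehyde 22.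

Step 11 (fragment union). The metalated sulfone may add only slowly to the hindered α-quaternary aldehyde and be consumed by self-condensation or by attack on the epoxide. Fallback: setting out from alcohol 14, the union would use a phosphorus ylide. Iodination (I2, PPh3, imidazole, CH2Cl2) gives the iodide F6, PPh3 in MeCN at 80 °C the phosphonium iodide F7, and NaN(SiMe3)2 in THF at −78 °C the ylide F8. Wittig reaction with aldehyde 5 gives the (Z)-alkene F9, which diimide reduction as in step 12 converts into epoxy ester 19.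

Further compounds
F1 | step 16 | (10S,11S)-diol, C10 epimer of 23 | C1C(=O)O[C@]2(C)CC[C@@H]1C[C@H](O)[C@@](C)(O)CC/C=C(/C)CC[C@@H]2O[Si](C)(C)C(C)(C)C
F2 | step 16 | macrocyclic α-hydroxy ketone (C10 ketone, C11 tertiary alcohol) | C1C(=O)O[C@]2(C)CC[C@@H]1CC(=O)[C@@](C)(O)CC/C=C(/C)CC[C@@H]2O[Si](C)(C)C(C)(C)C
F3 | step 13 | tert-butyl (3R)-3-(2-oxoethyl)-substituted (6R,7S)-6,7-dihydroxy keto-aldehyde ester (C5,C18-diol; C10 aldehyde; C11 ketone) | CC(C)(C)OC(=O)C[C@@H](CC=O)CC[C@@](C)(O)[C@@H](O)CC/C(C)=C\CCC(C)=O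
F4 | step 13 | C18 tert-butyldimethylsilyl ether of F3 | CC(C)(C)OC(=O)C[C@@H](CC=O)CC[C@@](C)(O)[C@@H](O[Si](C)(C)C(C)(C)C)CC/C(C)=C\CCC(C)=O
F5 | step 13 | seco acid of 22 (free C3 carboxylic acid, free tertiary C5 hydroxyl) | OC(=O)C[C@@H](CC=O)CC[C@@](C)(O)[C@@H](O[Si](C)(C)C(C)(C)C)CC/C(C)=C\CCC(C)=O
F6 | step 11 | tert-butyl (R)-4-(1,3-dioxolan-2-yl)-3-(iodomethyl)butanoate | CC(C)(C)OC(=O)C[C@@H](CC1OCCO1)CI
F7 | step 11 | [(R)-4-tert-butoxy-2-(1,3-dioxolan-2-ylmethyl)-4-oxobutyl]triphenylphosphonium iodide | CC(C)(C)OC(=O)C[C@@H](CC1OCCO1)C[P+](c2ccccc2)(c3ccccc3)c4ccccc4.[I-]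
F8 | step 11 | ylide from F7 | CC(C)(C)OC(=O)C[C@@H](CC1OCCO1)C=P(c2ccccc2)(c3ccccc3)c4ccccc4
F9 | step 11 | (4Z)-isomer of 18 | CC(C)(C)OC(=O)C[C@@H](CC1OCCO1)/C=C\[C@]2(C)O[C@H]2CC/C(C)=C\CCC3(C)OCCO3
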